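**Plan**
- Retrosynthesis: after removal of the Me3Si and MeOCH2 groups, the C5–C6 bond of ring A is cut (reverse of a 6π-electrocyclisation with loss of Me3SiOH). This works because C5 (prenyl) and C6 (OH) are neighbouring ring A carbons remote from the ring fusion, so they are the two ends of the hexatriene C6=C7–C7a=C3a–C4=C5 whose middle double bond is the furan C3a=C7a bond.
- The resulting divinylfuran is cut at C4=C5 (Julia–Kocienski olefination), at C6–C7 (carboxylation of the furan methyl group), at the furan–aryl bond (direct C–H arylation) and at the enol O–CH3 bond.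
- Forward: the furan ring is there from the start (a 3(2H)-furanone aromatised by O-methylation), the aryl ring is attached, the two arms are built on adjacent furan carbons, and ring A, the only ring made, is closed last.
- Stereochemistry: the target has no stereocentre; the only stereo element on the way, the E alkene of the dienyl arm, comes from the Julia–Kocienski step and disappears on aromatisation.

Key step: step 11

Remark (assumption): compounds 1, 3, 10 and 11 are taken as commercial, and the furanone enolate is assumed to react on oxygen with a hard methylating agent because only that path gives an aromatic furan.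
Notation: Ar = 4-methoxy-2-(methoxymethoxy)phenyl; the labels C2 to C7a are those of the benzofuran target and are used for the same atoms in the furan precursors (C4 is the former ester carbon, C7 the former methyl carbon).

Step 1
Reactants: 1 2-bromo-5-methoxyphenol
Product: 2 1-bromo-4-methoxy-2-(methoxymethoxy)benzene
Conditions: MeOCH2Cl, iPr2NEt, CH2Cl2, 0 °C → rt
Reagents that add atoms: chloromethyl methyl ether, COCCl
Why: Williamson-type O-alkylation of the phenol with the reactive α-chloro ether should give the methoxymethyl ether, which masks the acidic OH and is stable to all later basic steps.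

Step 2
Reactants: 3 ethyl 2-methyl-4-oxo-4,5-dihydrofuran-3-carboxylate
Product: 4 ethyl 4-methoxy-2-methylfuran-3-carboxylate
Conditions: Me2SO4 (1.2 equiv), K2CO3, acetone, reflux
Reagents that add atoms: dimethyl sulfate, COS(=O)(=O)OC
Why: Enolate O-alkylation with the hard electrophile dimethyl sulfate should be favoured over C-alkylation at the ring CH2 because only O-methylation delivers the aromatic 3-methoxyfuran.

Step 3
Reactants: 4 ethyl 4-methoxy-2-methylfuran-3-carboxylate; 2 1-bromo-4-methoxy-2-(methoxymethoxy)benzene
Product: 5 ethyl 5-Ar-4-methoxy-2-methylfuran-3-carboxylate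
Conditions: Pd(OAc)2 (5 mol %), PCy3·HBF4 (10 mol %), t-BuCO2H (30 mol %), K2CO3, DMA, 110 °C
Reagents that add atoms: none
Why: Palladium-catalysed direct C–H arylation by concerted metalation–deprotonation: zerovalent palladium formed from Pd(OAc)2 inserts into the C–Br bond of 2 and the arylpalladium pivalate metalates the only free furan position, the acidic α-C–H next to the methoxy group, so the regiochemistry is unambiguous.

Step 4
Reactants: 5 ethyl 5-Ar-4-methoxy-2-methylfuran-3-carboxylate
Product: 7 2-[5-Ar-3-(ethoxycarbonyl)-4-methoxyfuran-2-yl]acetic acid, via lithiated furan 6 (not isolated)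
Conditions: LiN(iPr)2 (1.3 equiv), THF, −78 °C; transfer into CO2-saturated THF, −78 → 0 °C; aq. HCl to pH 3, 0 °C
Reagents that add atoms: carbon dioxide, O=C=O
Why: Lateral lithiation and carboxylation: the 2-methyl group is vinylogously acidified by the 3-ester, so the amide base should give the extended enolate 6, which takes up CO2 at the exocyclic carbon as is known for 2-methyl-3-furoates, and any doubly carboxylated material should decarboxylate to 7 on acidification.

Step 5
Reactants: 7 2-[5-Ar-3-(ethoxycarbonyl)-4-methoxyfuran-2-yl]acetic acid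
Product: 8 2-[5-Ar-3-(hydroxymethyl)-4-methoxyfuran-2-yl]acetic acid
Conditions: LiBH4 (3 equiv), THF, 0 → 50 °C; water, then aq. NaH2PO4 to pH 4, 0 °C; used at once
Reagents that add atoms: none
Why: Chemoselective ester reduction: LiBH4 reduces esters but leaves the lithium carboxylate formed in the flask untouched, so the C4 ester should become the primary alcohol while the acetic acid arm keeps its oxidation level.

Step 6
Reactants: 8 2-[5-Ar-3-(hydroxymethyl)-4-methoxyfuran-2-yl]acetic acid
Product: 9 2-[5-Ar-3-formyl-4-methoxyfuran-2-yl]acetic acid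
Conditions: IBX (1.5 equiv), DMSO, rt
Reagents that add atoms: none
Why: IBX oxidation of a furylmethyl (benzylic-type) alcohol should stop at the aldehyde and tolerates a free carboxylic acid and the fully substituted electron-rich furan; a cyclic hydroxy-lactone tautomer of 9 would reopen under the basic conditions of step 9.

Step 7
Reactants: 10 5-bromo-2-methylpent-2-ene; 11 1-phenyl-1H-tetrazole-5-thiol
Product: 12 5-[(4-methylpent-3-en-1-yl)sulfanyl]-1-phenyl-1H-tetrazole
Conditions: K2CO3, acetone, reflux
Reagents that add atoms: none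
Why: SN2 S-alkylation of the soft tetrazolethiolate by the primary bromide should give the thioether without affecting the trisubstituted alkene.

Step 8
Reactants: 12 5-[(4-methylpent-3-en-1-yl)sulfanyl]-1-phenyl-1H-tetrazole
Product: 13 5-[(4-methylpent-3-en-1-yl)sulfonyl]-1-phenyl-1H-tetrazole
Conditions: (NH4)6Mo7O24·4H2O (10 mol %), 30 % aq. H2O2, EtOH, 0 °C → rt
Reagents that add atoms: hydrogen peroxide, OO
Why: Molybdate-catalysed sulfide oxidation with H2O2 should reach the sulfone while the far less nucleophilic trisubstituted alkene is left alone.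

Step 9
Reactants: 9 2-[5-Ar-3-formyl-4-methoxyfuran-2-yl]acetic acid; 13 5-[(4-methylpent-3-en-1-yl)sulfonyl]-1-phenyl-1H-tetrazole
Product: 14 2-{5-Ar-4-methoxy-3-[(1E)-5-methylhexa-1,4-dien-1-yl]furan-2-yl}acetic acid
Conditions: KN(SiMe3)2 (2.3 equiv) added to 9 + 13, DME, −78 → −20 °C; aq. HCl to pH 3
Reagents that add atoms: none
Why: Julia–Kocienski olefination under Barbier conditions: the first equivalent of base forms the potassium carboxylate, the sulfonyl carbanion adds to the aldehyde, and Smiles rearrangement with loss of SO2 and tetrazolate should give the E alkene, as is usual for 1-phenyltetrazolyl sulfones with a potassium counter-ion in DME, the low temperature sparing the skipped diene.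

Step 10
Reactants: 14 2-{5-Ar-4-methoxy-3-[(1E)-5-methylhexa-1,4-dien-1-yl]furan-2-yl}acetic acid
Product: 16 2-Ar-3-methoxy-4-[(1E)-5-methylhexa-1,4-dien-1-yl]-5-[2,2-bis(trimethylsilyloxy)ethenyl]furan, via trimethylsilyl ester 15 (not isolated)
Conditions: LiN(iPr)2 (1.05 equiv), THF, −78 °C; Me3SiCl (2.6 equiv), −78 → 0 °C; LiN(iPr)2 (1.15 equiv), −78 °C → rt; pentane, filtration under argon, used crude
Reagents that add atoms: chlorotrimethylsilane, C[Si](C)(C)Cl
Why: Silyl ketene acetal formation: the lithium carboxylate is O-silylated to ester 15, whose α-CH2 is the most acidic C–H in the molecule and is deprotonated at −78 °C, and the enolate should be trapped on oxygen by the Me3SiCl already present, which avoids a dianion and leaves the doubly allylic CH2 alone.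

Step 11
Reactants: 16 2-Ar-3-methoxy-4-[(1E)-5-methylhexa-1,4-dien-1-yl]-5-[2,2-bis(trimethylsilyloxy)ethenyl]furan
Product: 18 2-Ar-3-methoxy-5-(3-methylbut-2-en-1-yl)-6-(trimethylsilyloxy)-1-benzofuran, via dihydrobenzofuran 17 (not isolated)
Conditions: N,O-bis(trimethylsilyl)acetamide (1.5 equiv), degassed o-xylene (0.02 M), sealed tube, 160 °C; evaporation, used crude
Reagents that add atoms: none
Why: Proposed new method: on heating, the triene C6=C7–C7a=C3a–C4=C5 of 16 should reach its s-cis,s-cis conformer and close by a thermally allowed disrotatory six-electron electrocyclisation that joins C5 to C6 and forms ring A as a six-membered carbocycle (17), the electron-rich ketene acetal terminus and the only weakly aromatic furan C3a=C7a bond lowering the barrier. Loss of Me3SiOH from C5–H and C6–OSiMe3 of 17, directly or after a [1,5]-hydrogen shift, should then restore the furan and create the benzene ring, and because both oxygens on C6 carry the same silyl group only one aryl silyl ether can result. The closest known reaction type is the thermal 6π-electrocyclisation of 2,3-dialkenylfurans and 2,3-dialkenylindoles followed by aromatising elimination or oxidation; a bis-silyl ketene acetal as one terminus is the untested element. No stereocentre remains, since C5 of 17 is transient and becomes planar on aromatisation. Regiochemistry is fixed by the positions of the two arms on the furan (prenyl at C5, oxygen at C6), the E alkene keeps the inward position at C5 occupied by hydrogen only, and the silylacetamide converts liberated Me3SiOH into (Me3Si)2O so that it cannot protonate unreacted ketene acetal.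

Step 12
Reactants: 18 2-Ar-3-methoxy-5-(3-methylbut-2-en-1-yl)-6-(trimethylsilyloxy)-1-benzofuran
Product: 19 target
Conditions: 1 M aq. HCl, MeOH, rt → 40 °C
Reagents that add atoms: none
Why: Acid-catalysed methanolysis (acetal exchange and silyl ether solvolysis) should remove the methoxymethyl ether and the aryl trimethylsilyl ether in one operation, the dilute acid and low temperature sparing the 3-methoxy enol ether and the ortho-prenyl phenol.

**Compound list**
1 | 2-bromo-5-methoxyphenol | COc1ccc(Br)c(O)c1 | starting material
2 | 1-bromo-4-methoxy-2-(methoxymethoxy)benzene | COCOc1cc(OC)ccc1Br | intermediate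
3 | ethyl 2-methyl-4-oxo-4,5-dihydrofuran-3-carboxylate | CCOC(=O)C1=C(C)OCC1=O | starting material
4 | ethyl 4-methoxy-2-methylfuran-3-carboxylate | CCOC(=O)c1c(C)occ1OC | intermediate
5 | ethyl 4-methoxy-5-[4-methoxy-2-(methoxymethoxy)phenyl]-2-methylfuran-3-carboxylate | CCOC(=O)c1c(C)oc(-c2ccc(OC)cc2OCOC)c1OC | intermediate
6 | ethyl 2-(lithiomethyl)-4-methoxy-5-[4-methoxy-2-(methoxymethoxy)phenyl]furan-3-carboxylate (extended lithium enolate, not isolated) | CCOC(=O)c1c(C[Li])oc(-c2ccc(OC)cc2OCOC)c1OC | intermediate
7 | 2-{3-(ethoxycarbonyl)-4-methoxy-5-[4-methoxy-2-(methoxymethoxy)phenyl]furan-2-yl}acetic acid | CCOC(=O)c1c(CC(=O)O)oc(-c2ccc(OC)cc2OCOC)c1OC | intermediate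
8 | 2-{3-(hydroxymethyl)-4-methoxy-5-[4-methoxy-2-(methoxymethoxy)phenyl]furan-2-yl}acetic acid | OCc1c(CC(=O)O)oc(-c2ccc(OC)cc2OCOC)c1OC | intermediate
9 | 2-{3-formyl-4-methoxy-5-[4-methoxy-2-(methoxymethoxy)phenyl]furan-2-yl}acetic acid | O=Cc1c(CC(=O)O)oc(-c2ccc(OC)cc2OCOC)c1OC | intermediate
10 | 5-bromo-2-methylpent-2-ene | CC(C)=CCCBr | starting material
11 | 1-phenyl-1H-tetrazole-5-thiol | Sc1nnnn1-c1ccccc1 | starting material
12 | 5-[(4-methylpent-3-en-1-yl)sulfanyl]-1-phenyl-1H-tetrazole | CC(C)=CCCSc1nnnn1-c1ccccc1 | intermediate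
13 | 5-[(4-methylpent-3-en-1-yl)sulfonyl]-1-phenyl-1H-tetrazole | CC(C)=CCCS(=O)(=O)c1nnnn1-c1ccccc1 | intermediate
14 | 2-{4-methoxy-5-[4-methoxy-2-(methoxymethoxy)phenyl]-3-[(1E)-5-methylhexa-1,4-dien-1-yl]furan-2-yl}acetic acid | CC(C)=CC/C=C/c1c(CC(=O)O)oc(-c2ccc(OC)cc2OCOC)c1OC | intermediate
15 | trimethylsilyl 2-{4-methoxy-5-[4-methoxy-2-(methoxymethoxy)phenyl]-3-[(1E)-5-methylhexa-1,4-dien-1-yl]furan-2-yl}acetate (not isolated) | CC(C)=CC/C=C/c1c(CC(=O)O[Si](C)(C)C)oc(-c2ccc(OC)cc2OCOC)c1OC | intermediate
16 | 2-[4-methoxy-2-(methoxymethoxy)phenyl]-3-methoxy-4-[(1E)-5-methylhexa-1,4-dien-1-yl]-5-[2,2-bis(trimethylsilyloxy)ethenyl]furan | COc1ccc(-c2oc(C=C(O[Si](C)(C)C)O[Si](C)(C)C)c(/C=C/CC=C(C)C)c2OC)c(OCOC)c1 | intermediate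
17 | 2-[4-methoxy-2-(methoxymethoxy)phenyl]-3-methoxy-5-(3-methylbut-2-en-1-yl)-6,6-bis(trimethylsilyloxy)-5,6-dihydro-1-benzofuran (racemic at C5, not isolated) | COC1=C(c2ccc(OC)cc2OCOC)OC2=CC(O[Si](C)(C)C)(O[Si](C)(C)C)C(CC=C(C)C)C=C12 | intermediate
18 | 2-[4-methoxy-2-(methoxymethoxy)phenyl]-3-methoxy-5-(3-methylbut-2-en-1-yl)-6-(trimethylsilyloxy)-1-benzofuran | COc1ccc(-c2oc3cc(O[Si](C)(C)C)c(CC=C(C)C)cc3c2OC)c(OCOC)c1 | intermediate
19 | 2-(2-hydroxy-4-methoxyphenyl)-3-methoxy-5-(3-methylbut-2-en-1-yl)-1-benzofuran-6-ol | COc1ccc(-c2oc3cc(O)c(CC=C(C)C)cc3c2OC)c(O)c1 | target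

**Count**
Total steps: 12.
Longest linear sequence: 9 steps (3 to 19 through steps 2, 3, 4, 5, 6, 9, 10, 11 and 12).

**Steps most likely to fail**

Step 11. The ring closure may be too slow compared with protonation of the ketene acetal by adventitious or liberated silanol, or with oxygen-to-carbon silyl migration, so that the triene is lost before C5 and C6 join. The fallback keeps the same bond formation but uses a ketene. It sets out from acid 14, which with 1-chloro-N,N,2-trimethylprop-1-en-1-amine in CH2Cl2 under neutral conditions should give 2-{5-Ar-4-methoxy-3-[(1E)-5-methylhexa-1,4-dien-1-yl]furan-2-yl}acetyl chloride F1. Et3N in dilute toluene at 80 °C should dehydrochlorinate it to the dienylketene F2. This species should undergo the well-known dienylketene 6π-electrocyclisation (the ring-forming event of the Danheiser and Dötz benzannulations) and tautomerise to the phenol, the target's 2'-O-methoxymethyl ether F3. Treatment of F3 with aq. HCl in MeOH as in step 12 comes back to the route at 19.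

Step 9. The base may deprotonate the methylene between furan and carboxylate instead of driving the addition, excess base may move the skipped diene into conjugation, and the E selectivity may erode with this heteroaryl aldehyde. The fallback changes the olefination manifold and corrects the geometry afterwards. Bromide 10 and PPh3 in hot MeCN should give (4-methylpent-3-en-1-yl)triphenylphosphonium bromide F4. Its ylide (NaN(SiMe3)2, THF, −78 °C, one extra equivalent for the acid) should react with 9 in a Wittig reaction, which tolerates carboxylates, to give mainly the (Z)-dienyl acid F5. Thiyl-radical-catalysed Z to E equilibration (PhSSPh, visible light, benzene) then comes back to the route at 14.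

Step 5. The hydroxy acid may lactonise on acidification, and reduction of the flanked, electron-rich ester may be sluggish, so that 8 is not obtained cleanly. The fallback uses the lactone as the isolated intermediate. It sets out from 7: after the LiBH4 reduction, acidic work-up with pyridinium p-toluenesulfonate should close the hydroxy acid to 2-Ar-3-methoxy-4H-furo[3,2-c]pyran-6(7H)-one F6, a stable neutral compound that can be purified. LiOH (1.0 equiv) in THF–water should reopen it to lithium 2-[5-Ar-3-(hydroxymethyl)-4-methoxyfuran-2-yl]acetate F7. The dried salt is oxidised with IBX in DMSO and acidified to pH 3, which comes back to the route at 9.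

**Further compounds**
F1 | step 11 | 2-{4-methoxy-5-[4-methoxy-2-(methoxymethoxy)phenyl]-3-[(1E)-5-methylhexa-1,4-dien-1-yl]furan-2-yl}acetyl chloride | CC(C)=CC/C=C/c1c(CC(=O)Cl)oc(-c2ccc(OC)cc2OCOC)c1OC
F2 | step 11 | 2-{4-methoxy-5-[4-methoxy-2-(methoxymethoxy)phenyl]-3-[(1E)-5-methylhexa-1,4-dien-1-yl]furan-2-yl}ethenone (ketene) | CC(C)=CC/C=C/c1c(C=C=O)oc(-c2ccc(OC)cc2OCOC)c1OC
F3 | step 11 | 2-[4-methoxy-2-(methoxymethoxy)phenyl]-3-methoxy-5-(3-methylbut-2-en-1-yl)-1-benzofuran-6-ol | COc1ccc(-c2oc3cc(O)c(CC=C(C)C)cc3c2OC)c(OCOC)c1
F4 | step 9 | (4-methylpent-3-en-1-yl)triphenylphosphonium bromide | CC(C)=CCC[P+](c1ccccc1)(c1ccccc1)c1ccccc1.[Br-]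
F5 | step 9 | 2-{4-methoxy-5-[4-methoxy-2-(methoxymethoxy)phenyl]-3-[(1Z)-5-methylhexa-1,4-dien-1-yl]furan-2-yl}acetic acid | CC(C)=CC/C=C\c1c(CC(=O)O)oc(-c2ccc(OC)cc2OCOC)c1OC
F6 | step 5 | 3-methoxy-2-[4-methoxy-2-(methoxymethoxy)phenyl]-4H-furo[3,2-c]pyran-6(7H)-one | COc1c(-c2ccc(OC)cc2OCOC)oc2c1COC(=O)C2
F7 | step 5 | lithium 2-{3-(hydroxymethyl)-4-methoxy-5-[4-methoxy-2-(methoxymethoxy)phenyl]furan-2-yl}acetate | [Li+].[O-]C(=O)Cc1oc(-c2ccc(OC)cc2OCOC)c(OC)c1CO
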